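The 2,6,6-trimethylcyclohex-2-enyl ring of the target is the head-to-tail cyclisation product of the terminal isoprene unit of geranylgeraniol. Everything rests on one biocatalytic operation: a class 2 terpene cyclase (squalene–hopene cyclase type) protonates the terminal olefin, forms the ring σ-bond between the gem-dimethyl carbon C6 and the methine C1, and ends the cation cascade by proton loss from ring C3, which creates the C2=C3 double bond and the (S)-stereocentre at C1. The step exploits the 1,5-diene (isopropylidene plus trisubstituted olefin) hidden in that ring. The precursor is commercial, acyclic, achiral (2E,6E,10E)-geranylgeraniol; acylation with linoleoyl chloride completes the synthesis.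

Key step: step 1

Assumption: the cyclase variant is taken from an active-site library of the Alicyclobacillus acidocaldarius enzyme screened for first-ring termination with proton loss from the ring methylene; it is used as a recombinant whole-cell catalyst and is not counted as a synthetic step.

Step 1
Reactants: 1 (2E,6E,10E)-geranylgeraniol [(2E,6E,10E)-3,7,11,15-tetramethylhexadeca-2,6,10,14-tetraen-1-ol]
Product: 2 (2E,6E)-3,7-dimethyl-9-[(1S)-2,6,6-trimethylcyclohex-2-en-1-yl]nona-2,6-dien-1-ol
Conditions: squalene–hopene cyclase variant (class 2 terpene cyclase, E. coli whole cells), citrate buffer pH 6.0, SDS (0.05% w/v), 37 °C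
Reagents that add atoms: none
Why: The aspartic acid of the cyclase protonates C14 of the terminal olefin of 1, the C15 cation is attacked by C10 of the (E)-10,11-olefin and the C11 cation so formed loses a proton from C12, so that the ring σ-bond (C1–C6 of the new cyclohexene) and the ring double bond (C2=C3) arise in one cationic event. The closest known reaction type is the squalene–hopene-cyclase-catalysed head-to-tail cyclisation of acyclic polyprenols and prenyl ketones, of which variants that end after the first ring are the nearest case. The single ring closes in the 6-endo-trig mode (both carbons of the 10,11-olefin become ring atoms) through a chair-like fold. The stereocentre at ring C1 is controlled by the enzyme, whose all-chair, normal-series fold (the one that gives 5α-H in hopene) presents one face of C10 to the cation and should give (S). The step needs initiation at the terminal olefin only, termination after one ring and proton loss from the ring CH2 instead of the methyl group or the methine; the hydroxyl head group and the all-E chain of 1 fix the register so that only the terminal olefin reaches the acid, whereas the last two selectivities rest on the active-site residues of the variant (narrowed second-ring pocket, base near C12).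

Step 2
Reactants: 2 (2E,6E)-3,7-dimethyl-9-[(1S)-2,6,6-trimethylcyclohex-2-en-1-yl]nona-2,6-dien-1-ol, 3 linoleoyl chloride [(9Z,12Z)-octadeca-9,12-dienoyl chloride]
Product: 4 (2E,6E)-3,7-dimethyl-9-[(1S)-2,6,6-trimethylcyclohex-2-en-1-yl]nona-2,6-dien-1-yl (9Z,12Z)-octadeca-9,12-dienoate
Conditions: pyridine (2 equiv), DMAP (cat.), CH2Cl2, 0 °C to rt, argon
Reagents that add atoms: none
Why: DMAP-catalysed O-acylation (nucleophilic acyl substitution through the N-acylpyridinium ion) of the unhindered primary allylic alcohol should proceed cleanly, because pyridine takes up the HCl so that neither the allylic C–O bond nor the trisubstituted and skipped Z,Z-olefins meet acid, and no stereocentre is formed or touched.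

Compound list
1 | (2E,6E,10E)-geranylgeraniol, (2E,6E,10E)-3,7,11,15-tetramethylhexadeca-2,6,10,14-tetraen-1-ol | OC/C=C(\C)CC/C=C(\C)CC/C=C(\C)CCC=C(C)C | starting material
2 | (2E,6E)-3,7-dimethyl-9-[(1S)-2,6,6-trimethylcyclohex-2-en-1-yl]nona-2,6-dien-1-ol | OC/C=C(\C)CC/C=C(\C)CC[C@@H]1C(C)=CCCC1(C)C | intermediate
3 | linoleoyl chloride, (9Z,12Z)-octadeca-9,12-dienoyl chloride | CCCCC/C=C\C/C=C\CCCCCCCC(Cl)=O | starting material
4 | (2E,6E)-3,7-dimethyl-9-[(1S)-2,6,6-trimethylcyclohex-2-en-1-yl]nona-2,6-dien-1-yl (9Z,12Z)-octadeca-9,12-dienoate | CCCCC/C=C\C/C=C\CCCCCCCC(=O)OC/C=C(\C)CC/C=C(\C)CC[C@@H]1C(C)=CCCC1(C)C | target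

Total step count: 2
Longest linear sequence: 2 steps (1 → 2 → 4)

Steps most likely to fail (the route has only two steps, so both are given, the riskier first)

1. Step 1. The cation cascade may not stop after the first ring, with a second closure onto the 6,7-olefin. The proton may also be lost from the methyl group (exocyclic olefin) or from the methine (tetrasubstituted olefin, stereocentre lost) instead of the ring CH2. Turnover may be low because the lipophilic alcohol reaches the membrane-bound enzyme poorly. The fallback sets out from 1 and comes back to the route at 2, and it separates ring closure from olefin placement. A cyclase variant of the kind that ends the cascade after ring A by loss of a methyl proton should give the exocyclic isomer (2E,6E)-9-[(1S)-2,2-dimethyl-6-methylidenecyclohexyl]-3,7-dimethylnona-2,6-dien-1-ol F1 with the same enzyme-set stereocentre. A separate chemical step then moves the double bond into the ring by hydrogen-atom-transfer isomerisation: Co(salen)Cl (chloride complex of trivalent cobalt with N,N'-bis(3,5-di-tert-butylsalicylidene)-1,2-cyclohexanediamine), PhSiH3 (cat.), benzene, rt. This catalyst type acts on 1,1-disubstituted olefins and leaves trisubstituted olefins and the allylic alcohol alone. Return of the hydrogen atom from the less hindered ring CH2, not from the methine next to the quaternary carbon, should give 2 without touching the stereocentre.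

2. Step 2. Adventitious HCl may ionise the primary allylic alcohol or ester (allylic chloride, allylic transposition, acid-induced cyclisation of the polyene). The acid chloride may form a ketene with base, and the skipped diene may autoxidise during handling. The fallback sets out from 2 and comes back to the route at 4, and it replaces acyl chloride chemistry by a neutral biocatalytic esterification with commercial free linoleic acid: immobilised Candida antarctica lipase B, linoleic acid, hexane, 4 Å molecular sieves, 40 °C. No activating agent and no acid are present, and no new compound is made on this path (F0).

Further compounds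
F1 | step 1 | (2E,6E)-9-[(1S)-2,2-dimethyl-6-methylidenecyclohexyl]-3,7-dimethylnona-2,6-dien-1-ol | OC/C=C(\C)CC/C=C(\C)CC[C@@H]1C(=C)CCCC1(C)C
F0 | step 2 | none | none
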